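**Plan**
1. Retrosynthetic cuts, in order: the two ring-B O–Boc groups; the aryl ether bond O1–C7a of the dihydrofuran; the C2–C3 bond (aldol, then oxidation and asymmetric reduction); the C3a–CH2 bond (Pd/zinc enolate) and the C5 side-chain C=C (Wittig).
2. Forward: ring A is bought with all four substituent positions occupied (3-bromo-4,5-dihydroxybenzaldehyde) and ring B comes from 3,4-dihydroxybenzaldehyde. The chain C3a–C3–C2–aryl is joined, and the only ring to be made, the dihydrofuran, is closed last.
3. Enabling feature: in ring A the C7 hydroxyl is ortho to C7a. With a sacrificial OMe on C7a this is a guaiacol unit, and its two-electron oxidation reverses the polarity of C7a (O-stabilised cation), so the neutral C2–OH can bond to it. Reduction then expels the OMe and restores the arene with the C7 phenol already free.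
4. This avoids any alkoxide of the β-hydroxy-α-aryl ester, which under basic SNAr or metal-catalysed etherification would be prone to retro-aldol cleavage, dehydration and loss of configuration.
5. Stereochemistry: one catalytic transfer hydrogenation with dynamic kinetic resolution sets C2 (catalyst) and C3 (faster-reacting epimer, syn = later trans). The ring closure leaves the C2–O bond intact, and trans is also the thermodynamic arrangement.

Key step: step 10

Assumption: the benzofuran locants of the target (O1, C2, C3, C3a, C4–C7, C7a) are used for the corresponding atoms of all precursors in the explanations, while names carry their own locants. The ketal carbon of 13 may form in either configuration, which is irrelevant because it is erased in the same step.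

Step 1
Reactants: 1 3-bromo-4,5-dihydroxybenzaldehyde
Product: 2 3-bromo-5-hydroxy-4-methoxybenzaldehyde
Conditions: MeI (1.05 equiv), Li2CO3 (1.0 equiv), DMF, 45 °C
Reagents that add atoms: iodomethane CI
Why: The 4-OH, para to the formyl group and ortho to bromine, is much the more acidic phenol, so one equivalent of weak base should form only its phenoxide and the Williamson O-methylation should occur there, as in the known 4-O-selective alkylation of 3,4-dihydroxybenzaldehydes.

Step 2
Reactants: 2 3-bromo-5-hydroxy-4-methoxybenzaldehyde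
Product: 3 3-bromo-5-(tert-butyldimethylsilyloxy)-4-methoxybenzaldehyde
Conditions: TBSCl, imidazole, CH2Cl2, rt
Reagents that add atoms: tert-butyldimethylsilyl chloride CC(C)(C)[Si](C)(C)Cl
Why: Standard imidazole-promoted O-silylation masks the future C7 phenol for the ylide, organozinc, enolate and periodinane steps with a group that is orthogonal to the Boc carbonates used on ring B.

Step 3
Reactants: 3 3-bromo-5-(tert-butyldimethylsilyloxy)-4-methoxybenzaldehyde
Product: 4 methyl (E)-3-[3-bromo-5-(tert-butyldimethylsilyloxy)-4-methoxyphenyl]prop-2-enoate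
Conditions: Ph3P=CHCO2Me, toluene, 80 °C
Reagents that add atoms: methyl (triphenylphosphoranylidene)acetate COC(=O)C=P(c1ccccc1)(c1ccccc1)c1ccccc1
Why: Wittig olefination of an aromatic aldehyde with a stabilised ylide runs under neutral conditions and should give the (E)-cinnamate.

Step 4
Reactants: 4 methyl (E)-3-[3-bromo-5-(tert-butyldimethylsilyloxy)-4-methoxyphenyl]prop-2-enoate
Product: 5 methyl (E)-3-[3-(tert-butyldimethylsilyloxy)-4-methoxy-5-(2-methoxy-2-oxoethyl)phenyl]prop-2-enoate
Conditions: BrZnCH2CO2Me (from BrCH2CO2Me, Zn, cat. TMSCl, THF), Pd(dba)2 (2 mol %), Q-Phos (2 mol %), THF, rt → 50 °C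
Reagents that add atoms: methyl bromoacetate COC(=O)CBr, used as its zinc reagent bromo(2-methoxy-2-oxoethyl)zinc COC(=O)C[Zn]Br
Why: Palladium-catalysed α-arylation of a Reformatsky reagent (Negishi-type coupling) installs the arylacetate in one step, because the nearly neutral zinc enolate spares the cinnamate and the silyl ether and the bulky electron-rich ligand should cope with the ortho-methoxy bromide.

Step 5
Reactants: 6 3,4-dihydroxybenzaldehyde
Product: 7 3,4-bis(tert-butoxycarbonyloxy)benzaldehyde
Conditions: Boc2O (2.2 equiv), DMAP (5 mol %), THF, rt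
Reagents that add atoms: di-tert-butyl dicarbonate CC(C)(C)OC(=O)OC(=O)OC(C)(C)C
Why: DMAP-catalysed O-tert-butoxycarbonylation of phenols gives carbonates without α-hydrogens that resist enolates at low temperature, make ring B electron-poor for step 10 and leave under acid at the end.

Step 6
Reactants: 5 methyl (E)-3-[3-(tert-butyldimethylsilyloxy)-4-methoxy-5-(2-methoxy-2-oxoethyl)phenyl]prop-2-enoate; 7 3,4-bis(tert-butoxycarbonyloxy)benzaldehyde
Product: 9 methyl 3-[3,4-bis(tert-butoxycarbonyloxy)phenyl]-2-{3-(tert-butyldimethylsilyloxy)-2-methoxy-5-[(E)-3-methoxy-3-oxoprop-1-enyl]phenyl}-3-hydroxypropanoate (all four stereoisomers), via lithium enolate 8 (not isolated)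
Conditions: LiHMDS (1.05 equiv), THF, −78 °C; then 7, −78 °C; AcOH quench at −78 °C
Reagents that add atoms: none
Why: Lithium enolate aldol addition of an arylacetate to an aromatic aldehyde forms C2–C3 with one equivalent of base, no stereocontrol is sought because both new centres are erased or reset in steps 7 and 8, and the cold acidic quench should prevent retro-aldol cleavage and Boc transfer.

Step 7
Reactants: 9 the aldol mixture
Product: 10 methyl 3-[3,4-bis(tert-butoxycarbonyloxy)phenyl]-2-{3-(tert-butyldimethylsilyloxy)-2-methoxy-5-[(E)-3-methoxy-3-oxoprop-1-enyl]phenyl}-3-oxopropanoate (racemic, configurationally labile)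
Conditions: Dess–Martin periodinane (1.2 equiv), CH2Cl2, 0 °C → rt
Reagents that add atoms: none
Why: Dess–Martin oxidation of a benzylic β-hydroxy ester works under near-neutral conditions that spare the silyl ether, carbonates and cinnamate, and it merges all four isomers into one rapidly racemising β-keto ester.

Step 8
Reactants: 10 the β-keto ester
Product: 11 methyl (2R,3R)-3-[3,4-bis(tert-butoxycarbonyloxy)phenyl]-2-{3-(tert-butyldimethylsilyloxy)-2-methoxy-5-[(E)-3-methoxy-3-oxoprop-1-enyl]phenyl}-3-hydroxypropanoate
Conditions: RuCl(p-cymene)[(R,R)-TsDPEN] (2 mol %), HCO2H/Et3N (5:2), CH2Cl2, 30 °C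
Reagents that add atoms: none
Why: In this Noyori–Ikariya asymmetric transfer hydrogenation with dynamic kinetic resolution of an α-substituted β-keto ester, the (R,R)-catalyst should deliver hydride to the aryl ketone in the same sense as for acetophenone and benzoylacetates to set the (R)-carbinol C2, while C3 racemises quickly through the enol and the epimer that can hold its bulky aryl group anti to the incoming hydride (Felkin–Anh) should react faster to give the syn (2R,3R) isomer, with simple cinnamate C=C bonds remaining inert.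

Step 9
Reactants: 11 the (2R,3R)-silyl ether
Product: 12 methyl (2R,3R)-3-[3,4-bis(tert-butoxycarbonyloxy)phenyl]-3-hydroxy-2-{3-hydroxy-2-methoxy-5-[(E)-3-methoxy-3-oxoprop-1-enyl]phenyl}propanoate
Conditions: TBAF/AcOH (1:1, 1.2 equiv), THF, 0 °C
Reagents that add atoms: none
Why: Fluoride-mediated cleavage of an aryl silyl ether is fast at 0 °C, and the acetic acid buffer keeps the medium too weakly basic for retro-aldol cleavage, C3 epimerisation or carbonate loss.

Step 10
Reactants: 12 the (2R,3R)-guaiacol-type phenol
Product: 14 methyl (2R,3R)-2-[3,4-bis(tert-butoxycarbonyloxy)phenyl]-7-hydroxy-5-[(E)-3-methoxy-3-oxoprop-1-enyl]-2,3-dihydrobenzofuran-3-carboxylate, via fused o-quinone monoketal 13 (not isolated)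
Conditions: PhI(OAc)2 (1.05 equiv), CH2Cl2/(CF3)2CHOH (4:1), −20 → 0 °C; then Zn dust, AcOH, 0 °C, same flask
Reagents that add atoms: none
Why: Proposed new method: PhI(OAc)2 binds the C7 phenol of 12 and two-electron oxidation gives a phenoxenium ion whose charge sits mainly on C7a, where the methoxy oxygen stabilises it as an oxocarbenium ion, so the neutral C2 hydroxyl, held in reach by C3 and C3a, adds to give the fused o-quinone monoketal 13; zinc in acetic acid then passes two electrons into the dienone, methanol leaves C7a and ring A regains aromaticity as the C7 phenol of 14. The closest known reaction types are the oxidative dearomatisation of 2-methoxyphenols to masked o-benzoquinones by external or tethered alcohols and the zinc/acetic acid reductive cleavage of α-oxygenated ketones, o-quinol acetates and quinone monoketals, and the new element is their union into a net exchange of an aryl methyl ether for a tethered secondary alkoxy group. The only ring closed is the dihydrofuran (O1–C7a, 5-exo-trig onto the C7a=O+Me terminus), and the only new stereocentre, the ketal carbon of 13, is erased on rearomatisation, while C2 and C3 persist because the C2–O bond is never broken and no base is present to cause retro-aldol cleavage, E1cB dehydration or enolisation at C3. Site selectivity for C7a over the equally reachable C4–H (para to the phenol) rests on the methoxy group, since isovanillate-type phenols are ketalised at the methoxy-bearing carbon, and the C5 acrylate is meta to C7–OH and so does not oppose the cation. Chemoselectivity rests on the two Boc carbonates, which should keep ring B from being oxidised and from attacking C4 or C7a as a carbon nucleophile (dihydrophenanthrene formation). In the reductive half the ring fusion holds O1 near the dienone plane and leaves OMe pseudo-axial, so only the C7a–OMe σ* orbital overlaps with the reduced π system, and a mis-cleavage of C7a–O1 would merely return 12 for recycling.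

Step 11
Reactants: 14 the bis-Boc dihydrobenzofuran
Product: 15 methyl (2R,3R)-2-(3,4-dihydroxyphenyl)-7-hydroxy-5-[(E)-3-methoxy-3-oxoprop-1-enyl]-2,3-dihydrobenzofuran-3-carboxylate (target)
Conditions: TFA/CH2Cl2 (1:4), 0 °C → rt
Reagents that add atoms: none
Why: Acidolysis of aryl tert-butyl carbonates (loss of the tert-butyl cation, then decarboxylation) frees the catechol without base, leaves both methyl esters and the acrylate untouched, cannot enolise C3, and even a reversible ionisation of the benzylic C2–O bond would re-close trans to the fixed C3 centre.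

**Compound list**
1 | 3-bromo-4,5-dihydroxybenzaldehyde | O=Cc1cc(O)c(O)c(Br)c1 | starting material
2 | 3-bromo-5-hydroxy-4-methoxybenzaldehyde | O=Cc1cc(O)c(OC)c(Br)c1 | intermediate
3 | 3-bromo-5-(tert-butyldimethylsilyloxy)-4-methoxybenzaldehyde | O=Cc1cc(O[Si](C)(C)C(C)(C)C)c(OC)c(Br)c1 | intermediate
4 | methyl (E)-3-[3-bromo-5-(tert-butyldimethylsilyloxy)-4-methoxyphenyl]prop-2-enoate | COC(=O)/C=C/c1cc(O[Si](C)(C)C(C)(C)C)c(OC)c(Br)c1 | intermediate
5 | methyl (E)-3-[3-(tert-butyldimethylsilyloxy)-4-methoxy-5-(2-methoxy-2-oxoethyl)phenyl]prop-2-enoate | COC(=O)/C=C/c1cc(O[Si](C)(C)C(C)(C)C)c(OC)c(CC(=O)OC)c1 | intermediate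
6 | 3,4-dihydroxybenzaldehyde | O=Cc1ccc(O)c(O)c1 | starting material
7 | 3,4-bis(tert-butoxycarbonyloxy)benzaldehyde | O=Cc1ccc(OC(=O)OC(C)(C)C)c(OC(=O)OC(C)(C)C)c1 | intermediate
8 | lithium enolate of 5 (enolate geometry not defined, not isolated) | [Li+].COC(=O)/C=C/c1cc(O[Si](C)(C)C(C)(C)C)c(OC)c(C=C([O-])OC)c1 | intermediate
9 | aldol adduct, all four stereoisomers | COC(=O)/C=C/c1cc(O[Si](C)(C)C(C)(C)C)c(OC)c(c1)C(C(=O)OC)C(O)c1ccc(OC(=O)OC(C)(C)C)c(OC(=O)OC(C)(C)C)c1 | intermediate
10 | α-aryl β-keto ester, racemic and labile | COC(=O)/C=C/c1cc(O[Si](C)(C)C(C)(C)C)c(OC)c(c1)C(C(=O)OC)C(=O)c1ccc(OC(=O)OC(C)(C)C)c(OC(=O)OC(C)(C)C)c1 | intermediate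
11 | (2R,3R)-β-hydroxy ester, C7 O-TBS | COC(=O)/C=C/c1cc(O[Si](C)(C)C(C)(C)C)c(OC)c(c1)[C@@H](C(=O)OC)[C@H](c1ccc(OC(=O)OC(C)(C)C)c(OC(=O)OC(C)(C)C)c1)O | intermediate
12 | (2R,3R)-β-hydroxy ester, free C7 phenol | COC(=O)/C=C/c1cc(O)c(OC)c(c1)[C@@H](C(=O)OC)[C@H](c1ccc(OC(=O)OC(C)(C)C)c(OC(=O)OC(C)(C)C)c1)O | intermediate
13 | methyl (2R,3R)-2-[3,4-bis(tert-butoxycarbonyloxy)phenyl]-7a-methoxy-5-[(E)-3-methoxy-3-oxoprop-1-enyl]-7-oxo-2,3,7,7a-tetrahydrobenzofuran-3-carboxylate (C7a either configuration, not isolated) | COC(=O)/C=C/C1=CC(=O)C2(OC)C(=C1)[C@@H](C(=O)OC)[C@H](c1ccc(OC(=O)OC(C)(C)C)c(OC(=O)OC(C)(C)C)c1)O2 | intermediate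
14 | methyl (2R,3R)-2-[3,4-bis(tert-butoxycarbonyloxy)phenyl]-7-hydroxy-5-[(E)-3-methoxy-3-oxoprop-1-enyl]-2,3-dihydrobenzofuran-3-carboxylate | COC(=O)/C=C/c1cc(O)c2c(c1)[C@@H](C(=O)OC)[C@H](c1ccc(OC(=O)OC(C)(C)C)c(OC(=O)OC(C)(C)C)c1)O2 | intermediate
15 | methyl (2R,3R)-2-(3,4-dihydroxyphenyl)-7-hydroxy-5-[(E)-3-methoxy-3-oxoprop-1-enyl]-2,3-dihydrobenzofuran-3-carboxylate | COC(=O)/C=C/c1cc(O)c2c(c1)[C@@H](C(=O)OC)[C@H](c1ccc(O)c(O)c1)O2 | target

**Step count and risks**

Total step count: 11. Longest linear sequence: 10 (steps 1–4 and 6–11).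

Steps most likely to fail:

1. **Step 10.**
   - What may go wrong: the ring oxygen may be expelled instead of methoxide in the reductive half. The ketal may dimerise by Diels–Alder reaction or tautomerise towards the benzofuran oxidation level before it is reduced. The hydroxyl may also attack competitively at C4.
   - Fallback (known chemistry, closing the ring from the other side), setting out from 12: an Adler-type periodate oxidation (NaIO4, aqueous THF, 0 °C) should remove the methyl group as methanol and give the o-quinone F1. Sodium dithionite reduces this in the same flask to the ring-A catechol F2. TFA in CH2Cl2 then removes both carbonates to give the Boc-free tetraphenol alcohol F3. Its now p-hydroxy-activated benzylic alcohol should ionise (quinone-methide-type cation) and be captured by the C7a hydroxyl anti to the C3 ester. C3, which is not touched by acid, therefore dictates the trans (2R,3R) ring, and the route is rejoined at 15.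

2. **Step 8.**
   - What may go wrong: the rate difference between the two interconverting C3 epimers may be insufficient, giving poor syn/anti selection, while the carbinol sense is the safer element.
   - Fallback, setting out from 10: the reduction is run for carbinol selectivity only, and 11 is carried on together with its C3 epimer, the (2S,3R)-silyl ether F4. Buffered desilylation gives 12 plus the (2S,3R)-phenol F5. The conditions of step 10 should convert F5 through the epimeric ketal F6 into the cis-(2R,3S)-dihydrobenzofuran F7. Catalytic DBU in toluene at rt then equilibrates C3 through the ester enolate to the more stable trans isomer (known cis-to-trans epimerisation of 2-aryl-2,3-dihydrobenzofuran-3-carboxylates). The whole material thus converges on 14.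

3. **Step 4.**
   - What may go wrong: oxidative addition at the ortho-methoxy bromide may be slow, which leaves time for self-condensation of the zinc enolate and Heck-type consumption of the cinnamate.
   - Fallback, setting out from 4: palladium-catalysed arylation of dimethyl malonate (Pd2(dba)3, P(t-Bu)3·HBF4, K3PO4, toluene, 80 °C) gives the aryl malonate F8. Krapcho dealkoxycarbonylation (LiCl, wet DMSO, 130 °C), expected to cleave the aryl silyl ether as well, gives the phenolic arylacetate F9. Resilylation (TBSCl, imidazole) then returns to 5.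

Further compounds
F1 | step 10 | methyl (2R,3R)-3-[3,4-bis(tert-butoxycarbonyloxy)phenyl]-3-hydroxy-2-{5-[(E)-3-methoxy-3-oxoprop-1-enyl]-2,3-dioxocyclohexa-4,6-dienyl}propanoate (o-quinone) | COC(=O)/C=C/C1=CC(=O)C(=O)C(=C1)[C@@H](C(=O)OC)[C@H](c1ccc(OC(=O)OC(C)(C)C)c(OC(=O)OC(C)(C)C)c1)O
F2 | step 10 | methyl (2R,3R)-3-[3,4-bis(tert-butoxycarbonyloxy)phenyl]-2-{2,3-dihydroxy-5-[(E)-3-methoxy-3-oxoprop-1-enyl]phenyl}-3-hydroxypropanoate | COC(=O)/C=C/c1cc(O)c(O)c(c1)[C@@H](C(=O)OC)[C@H](c1ccc(OC(=O)OC(C)(C)C)c(OC(=O)OC(C)(C)C)c1)O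
F3 | step 10 | methyl (2R,3R)-2-{2,3-dihydroxy-5-[(E)-3-methoxy-3-oxoprop-1-enyl]phenyl}-3-(3,4-dihydroxyphenyl)-3-hydroxypropanoate | COC(=O)/C=C/c1cc(O)c(O)c(c1)[C@@H](C(=O)OC)[C@H](c1ccc(O)c(O)c1)O
F4 | step 8 | (2S,3R)-epimer of 11 | COC(=O)/C=C/c1cc(O[Si](C)(C)C(C)(C)C)c(OC)c(c1)[C@H](C(=O)OC)[C@H](c1ccc(OC(=O)OC(C)(C)C)c(OC(=O)OC(C)(C)C)c1)O
F5 | step 8 | (2S,3R)-epimer of 12 | COC(=O)/C=C/c1cc(O)c(OC)c(c1)[C@H](C(=O)OC)[C@H](c1ccc(OC(=O)OC(C)(C)C)c(OC(=O)OC(C)(C)C)c1)O
F6 | step 8 | C3 epimer of ketal 13 | COC(=O)/C=C/C1=CC(=O)C2(OC)C(=C1)[C@H](C(=O)OC)[C@H](c1ccc(OC(=O)OC(C)(C)C)c(OC(=O)OC(C)(C)C)c1)O2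
F7 | step 8 | methyl (2R,3S)-2-[3,4-bis(tert-butoxycarbonyloxy)phenyl]-7-hydroxy-5-[(E)-3-methoxy-3-oxoprop-1-enyl]-2,3-dihydrobenzofuran-3-carboxylate (cis) | COC(=O)/C=C/c1cc(O)c2c(c1)[C@H](C(=O)OC)[C@H](c1ccc(OC(=O)OC(C)(C)C)c(OC(=O)OC(C)(C)C)c1)O2
F8 | step 4 | dimethyl 2-{3-(tert-butyldimethylsilyloxy)-2-methoxy-5-[(E)-3-methoxy-3-oxoprop-1-enyl]phenyl}malonate | COC(=O)/C=C/c1cc(O[Si](C)(C)C(C)(C)C)c(OC)c(c1)C(C(=O)OC)C(=O)OC
F9 | step 4 | methyl (E)-3-[3-hydroxy-4-methoxy-5-(2-methoxy-2-oxoethyl)phenyl]prop-2-enoate | COC(=O)/C=C/c1cc(O)c(OC)c(CC(=O)OC)c1
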